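The single-handed catalyst in flask ash works on a racemate of left-handed and right-handed substrate, with [partner] and [protic impurity] as charged; flask elm differs in carrying more protic impurity.

| flask | left-handed substrate | right-handed substrate | partner | protic impurity | catalyst | remark | time |
|---|---|---|---|---|---|---|---|
| ash | 0.020 M | 0.020 M | 0.022 M | 0.020 M | 100 µM | the very flask that is asked about, followed so far |  |
| elm | 0.020 M | 0.020 M | 0.022 M | 0.030 M | 100 µM | run made earlier |  |
| flask | 0.020 M | 0.020 M | 0.0220 M | 0.0200 M | 100 µM |  | 80 min |

| run | time / min | left-handed substrate / % | right-handed substrate / % |
|---|---|---|---|
| ash | 1.33 | 47.9 | 49.3 |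
| ash | 3.00 | 48.5 | 47.8 |
| ash | 6.00 | 45.5 | 47.7 |
| ash | 15.0 | 43.9 | 44.8 |
| elm | 8.00 | 45.8 | 47.6 |
| elm | 15.0 | 43.3 | 45.3 |
| elm | 25.0 | 40.8 | 44.2 |
| elm | 30.0 | 40.3 | 42.3 |

(scatter of a reading: 0.5 percentage points)

- catalyst is single-handed; left-handed substrate and right-handed substrate are mirror images of each other, charged as a racemate, each of them at the stated concentration
- the numbers in the tables scatter by 0.5 percentage points (one standard deviation)
- an excess is the difference of the two amounts in percent of their sum
- an excess is below zero if the other one leads

* part of the left-handed substrate and right-handed substrate charged together that has reacted at 80 min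
* excess of left-handed product over right-handed product in the product at 80 min
* excess of right-handed substrate over left-handed substrate among what is left of the two at 80 min

Both substrates meet the same partner and the same catalyst, so I divided their two rates of loss, and time dropped out, along with whatever slowed the runs. Pooled over the elm readings this gave 1.48 as a reading of the selectivity factor, the logarithm of the fraction of left-handed substrate remaining divided by that of the right-handed. By my own reckoning the product would begin at an excess of 19.5% of left-handed product, provided it stayed as formed; the readings of both runs are of the substrates.

The forecast, reasoning that “the impurity seems to kill catalyst or divert partner”, gave 29% reacted, 16.5% for the product and 6.8% for the substrate.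

At 80 min flask ash gave 27.5% reacted, an excess of 0.428% in the product and 7.60% in the substrate.

    partner + catalyst + right-handed substrate → catalyst + right-handed product (k = 4400 M⁻² min⁻¹)
    partner + catalyst + left-handed substrate → catalyst + left-handed product (k = 7100 M⁻² min⁻¹)
    partner + protic impurity → quenched reagent (k = 0.680 M⁻¹ min⁻¹)
    left-handed product ⇌ right-handed product (k = 0.0800 min⁻¹)
    catalyst ⇌ dormant form (K = 0.340, k = 0.0560 min⁻¹)

The product excess in flask ash stood 16 percentage points below the forecast. Left-handed product turns into right-handed product with a half-life of 8.7 min, forward step alone, short against the 80 min of the run. I carried the selectivity factor over to the substrates: in flask ash, 67% of the charged left-handed substrate remaining and 1.48 gave 76.3% of the charged right-handed, where 78% stood. In the neighbour flask with 0.055 M of partner, 30% of the charged left-handed substrate remained at 80 min, 1.48 gave 44.9% of the charged right-handed, and 48% stood.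

The runs come from a simulation for an exercise, and the scatter is random.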